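Everything rests on the biaryl bond between C4 of the phenanthrene (ring C, the α-carbon next to the C3 hydroxyl; C2 is blocked by Cl) and the carbon of the 4-hydroxyphenethyl ring D that lies ortho to its hydroxyl (para blocked by the ethylene bridge). Both are nucleophilic carbons ortho to free phenols, so they are united as partners of like polarity by an iron-catalysed dehydrogenative phenol coupling, which closes the 12-membered macrocycle as the last operation. Its precursor is the open triphenol 17, assembled by Suzuki–Miyaura union of a phenanthrene boronate (fragment 1, from 6-bromovanillin) with a bibenzyl bromide (fragment 2).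

Key step: step 11

Remark: the target is drawn without stereodescriptors, so any helical or axial chirality of the twisted macrocycle is taken as unspecified and the route delivers it as a racemate; no stereocentre occurs anywhere in the route.

Labels used below: ring A = methoxy ring of the phenanthrene, ring B = central ring, ring C = chlorophenol ring of the phenanthrene, ring D = 4-hydroxyphenethyl ring, ring E = chlorophenol ring carrying the ethylene bridge. Phenanthrene numbering is kept as in the target throughout: Cl at C2, O at C3, ring E at C6, OMe at C7.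

Step 1
Reactants: 1 2-bromo-4-hydroxy-5-methoxybenzaldehyde (6-bromovanillin); 2 [3-(benzyloxy)-4-chlorophenyl]boronic acid
Product: 3 2-[3-(benzyloxy)-4-chlorophenyl]-4-hydroxy-5-methoxybenzaldehyde
Conditions: Pd(dppf)Cl2 (3 mol %), K2CO3, 1,4-dioxane/H2O, 90 °C
Reagents that add atoms: none
Why: Suzuki–Miyaura coupling; the C–Br bond ortho to the formyl group adds readily to zerovalent palladium, the aryl chloride of 2 is inert to the dppf catalyst and the phenol is carried as its phenoxide.

Step 2
Reactants: 3 2-[3-(benzyloxy)-4-chlorophenyl]-4-hydroxy-5-methoxybenzaldehyde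
Product: 4 5-[3-(benzyloxy)-4-chlorophenyl]-4-formyl-2-methoxyphenyl trifluoromethanesulfonate
Conditions: Tf2O, pyridine, CH2Cl2, 0 °C
Reagents that add atoms: trifluoromethanesulfonic anhydride, O=S(=O)(OS(=O)(=O)C(F)(F)F)C(F)(F)F
Why: O-sulfonylation of the acidic vanillin-type phenol turns this oxygen into the leaving group for the later cross-coupling and keeps the aldehyde electrophilic for the Wittig step.

Step 3
Reactants: 4 5-[3-(benzyloxy)-4-chlorophenyl]-4-formyl-2-methoxyphenyl trifluoromethanesulfonate
Product: 5 5-[3-(benzyloxy)-4-chlorophenyl]-2-methoxy-4-(2-methoxyethenyl)phenyl trifluoromethanesulfonate (E/Z mixture)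
Conditions: Ph3P(CH2OMe)Cl, NaN(SiMe3)2, THF, 0 °C; then 4, −78 °C → rt
Reagents that add atoms: (methoxymethyl)triphenylphosphonium chloride, COC[P+](c1ccccc1)(c1ccccc1)c1ccccc1.[Cl-]
Why: Wittig methoxymethylenation with the preformed ylide adds the carbon that becomes C10; attack on the aldehyde at low temperature should outpace attack on the triflate, and the E/Z ratio is irrelevant because both isomers give the same cation in step 4.

Step 4
Reactants: 5 5-[3-(benzyloxy)-4-chlorophenyl]-2-methoxy-4-(2-methoxyethenyl)phenyl trifluoromethanesulfonate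
Product: 6 3-(benzyloxy)-2-chloro-7-methoxyphenanthren-6-yl trifluoromethanesulfonate
Conditions: Bi(OTf)3 (5 mol %), ClCH2CH2Cl, rt → 50 °C
Reagents that add atoms: none
Why: Acid-catalysed cyclisation of a 2-(2-arylphenyl)vinyl ether (oxocarbenium Friedel–Crafts alkylation, then loss of methanol to the aromatic phenanthrene); ring C is attacked para to the benzyloxy group, the activated and unhindered position, which places Cl at C2 and O at C3.

Step 5
Reactants: 7 2-bromo-3-hydroxybenzaldehyde
Product: 8 2-bromo-6-chloro-3-hydroxybenzaldehyde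
Conditions: SO2Cl2, CH2Cl2/Et2O, 0 °C → rt
Reagents that add atoms: sulfuryl chloride, O=S(=O)(Cl)Cl
Why: Electrophilic aromatic chlorination of the phenol; Br blocks one ortho position and the other (C4) is para to the formyl group and deactivated, so substitution should go para to OH.

Step 6
Reactants: 8 2-bromo-6-chloro-3-hydroxybenzaldehyde
Product: 9 3-(benzyloxy)-2-bromo-6-chlorobenzaldehyde
Conditions: BnBr, K2CO3, DMF, rt
Reagents that add atoms: benzyl bromide, BrCc1ccccc1
Why: Williamson etherification protects the phenol for the ylide, diimide and cross-coupling steps with a group that is removed later together with the other two.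

Step 7
Reactants: 9 3-(benzyloxy)-2-bromo-6-chlorobenzaldehyde; 10 1-(benzyloxy)-4-(chloromethyl)benzene (4-benzyloxybenzyl chloride)
Product: 13 1-(benzyloxy)-3-{2-[4-(benzyloxy)phenyl]ethenyl}-2-bromo-4-chlorobenzene (E/Z mixture), via phosphonium chloride 11 (not isolated), via phosphorus ylide 12 (not isolated)
Conditions: 10, PPh3, MeCN, reflux; solvent exchange to THF; KOt-Bu, 0 °C; then 9, 0 °C → rt
Reagents that add atoms: none
Why: Quaternisation of PPh3 by the activated benzylic chloride, deprotonation to the semi-stabilised ylide and Wittig olefination of the non-enolisable aldehyde 9 in one flask; the alkene geometry is irrelevant because the double bond is reduced next.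

Step 8
Reactants: 13 1-(benzyloxy)-3-{2-[4-(benzyloxy)phenyl]ethenyl}-2-bromo-4-chlorobenzene
Product: 14 1-(benzyloxy)-3-{2-[4-(benzyloxy)phenyl]ethyl}-2-bromo-4-chlorobenzene
Conditions: TsNHNH2, NaOAc, DME/H2O, reflux
Reagents that add atoms: none
Why: Diimide reduction; the diazene formed from the sulfonyl hydrazide transfers H2 to the C=C bond in a concerted syn fashion and leaves aryl bromide, aryl chloride and benzyl ethers untouched, which hydrogenation over palladium would endanger.

Step 9
Reactants: 6 3-(benzyloxy)-2-chloro-7-methoxyphenanthren-6-yl trifluoromethanesulfonate; 14 1-(benzyloxy)-3-{2-[4-(benzyloxy)phenyl]ethyl}-2-bromo-4-chlorobenzene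
Product: 16 3-(benzyloxy)-6-{6-(benzyloxy)-2-[2-(4-(benzyloxy)phenyl)ethyl]-3-chlorophenyl}-2-chloro-7-methoxyphenanthrene, via pinacol boronate 15 (not isolated)
Conditions: 6, B2pin2, Pd(dppf)Cl2 (5 mol %), KOAc, 1,4-dioxane, 90 °C; then 14, aq K3PO4, 100 °C
Reagents that add atoms: none
Why: Miyaura borylation of the triflate followed in the same flask by Suzuki–Miyaura coupling with the hindered bromide; the dppf catalyst activates C–OTf and C–Br but not the two C–Cl bonds, and the more hindered partner is used as the halide to limit protodeboronation.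

Step 10
Reactants: 16 3-(benzyloxy)-6-{6-(benzyloxy)-2-[2-(4-(benzyloxy)phenyl)ethyl]-3-chlorophenyl}-2-chloro-7-methoxyphenanthrene
Product: 17 2-chloro-6-{3-chloro-6-hydroxy-2-[2-(4-hydroxyphenyl)ethyl]phenyl}-7-methoxyphenanthren-3-ol
Conditions: BCl3, pentamethylbenzene, CH2Cl2, −78 °C → −40 °C; aqueous work-up
Reagents that add atoms: none
Why: Lewis-acid debenzylation with pentamethylbenzene as benzyl cation scavenger should cleave the three benzyl ethers at low temperature without touching the aryl chlorides or the methyl ether.

Step 11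
Reactants: 17 2-chloro-6-{3-chloro-6-hydroxy-2-[2-(4-hydroxyphenyl)ethyl]phenyl}-7-methoxyphenanthren-3-ol
Product: 18 target CNP0310669.0 (macrocycle in which phenanthrene C4 is bonded to the ring D carbon ortho to its hydroxyl)
Conditions: FeCl3 (10 mol %), t-BuOOt-Bu (1.2 equiv), (CF3)2CHOH, rt, 1 mM, slow addition of 17
Reagents that add atoms: none
Why: FeCl3 binds the phenols and, with the peroxide as terminal oxidant, turns the most easily oxidised one, the 2-naphthol-like phenanthren-3-ol, into an iron-bound aryloxyl radical whose spin sits mainly on C4; the ortho carbon of the ring D phenol adds to C4, and a second one-electron oxidation with loss of two protons restores both aromatic rings. The closest known reaction type is the FeCl3/peroxide cross-dehydrogenative coupling of phenols with 2-naphthols in fluorinated alcohol, and phenanthren-3-ols are known to couple oxidatively at C4. The 12-membered ring closes by C–C bond formation between two sp2 carbons, endo with respect to the C4–C4a bond (formally 12-endo-trig), the ring D arm reaching the π face at C4 from above the phenanthrene plane, where the near-perpendicular ring E holds it. No stereocentre is formed and the twisted macrocycle should arise as a racemate. The step needs C–C coupling at exactly these two ortho carbons, ring closure in preference to dimerisation, and no reaction of ring E: Cl at C2 and the ethylene bridge para to the ring D hydroxyl leave only the wanted ortho positions open, chelation of two phenolates on one iron favours ortho–ortho C–C over C–O union, the ring E phenol is the hardest to oxidise and its one free ortho carbon cannot reach C4, and high dilution suppresses intermolecular coupling.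

Compound list
1 | 2-bromo-4-hydroxy-5-methoxybenzaldehyde (6-bromovanillin) | O=Cc1cc(OC)c(O)cc1Br | starting material
2 | [3-(benzyloxy)-4-chlorophenyl]boronic acid | OB(O)c1ccc(Cl)c(OCc2ccccc2)c1 | starting material
3 | 2-[3-(benzyloxy)-4-chlorophenyl]-4-hydroxy-5-methoxybenzaldehyde | O=Cc1cc(OC)c(O)cc1-c1ccc(Cl)c(OCc2ccccc2)c1 | intermediate
4 | 5-[3-(benzyloxy)-4-chlorophenyl]-4-formyl-2-methoxyphenyl trifluoromethanesulfonate | O=Cc1cc(OC)c(OS(=O)(=O)C(F)(F)F)cc1-c1ccc(Cl)c(OCc2ccccc2)c1 | intermediate
5 | 5-[3-(benzyloxy)-4-chlorophenyl]-2-methoxy-4-(2-methoxyethenyl)phenyl trifluoromethanesulfonate (E/Z mixture) | COC=Cc1cc(OC)c(OS(=O)(=O)C(F)(F)F)cc1-c1ccc(Cl)c(OCc2ccccc2)c1 | intermediate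
6 | 3-(benzyloxy)-2-chloro-7-methoxyphenanthren-6-yl trifluoromethanesulfonate | COc1cc2ccc3cc(Cl)c(OCc4ccccc4)cc3c2cc1OS(=O)(=O)C(F)(F)F | intermediate
7 | 2-bromo-3-hydroxybenzaldehyde | O=Cc1cccc(O)c1Br | starting material
8 | 2-bromo-6-chloro-3-hydroxybenzaldehyde | O=Cc1c(Cl)ccc(O)c1Br | intermediate
9 | 3-(benzyloxy)-2-bromo-6-chlorobenzaldehyde | O=Cc1c(Cl)ccc(OCc2ccccc2)c1Br | intermediate
10 | 1-(benzyloxy)-4-(chloromethyl)benzene | ClCc1ccc(OCc2ccccc2)cc1 | starting material
11 | [4-(benzyloxy)benzyl]triphenylphosphonium chloride (not isolated) | [Cl-].c1ccc(cc1)[P+](Cc1ccc(OCc2ccccc2)cc1)(c1ccccc1)c1ccccc1 | intermediate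
12 | [4-(benzyloxy)benzylidene]triphenylphosphorane (not isolated) | c1ccc(cc1)P(=Cc1ccc(OCc2ccccc2)cc1)(c1ccccc1)c1ccccc1 | intermediate
13 | 1-(benzyloxy)-3-{2-[4-(benzyloxy)phenyl]ethenyl}-2-bromo-4-chlorobenzene (E/Z mixture) | Clc1ccc(OCc2ccccc2)c(Br)c1C=Cc1ccc(OCc2ccccc2)cc1 | intermediate
14 | 1-(benzyloxy)-3-{2-[4-(benzyloxy)phenyl]ethyl}-2-bromo-4-chlorobenzene | Clc1ccc(OCc2ccccc2)c(Br)c1CCc1ccc(OCc2ccccc2)cc1 | intermediate
15 | 2-[3-(benzyloxy)-2-chloro-7-methoxyphenanthren-6-yl]-4,4,5,5-tetramethyl-1,3,2-dioxaborolane (not isolated) | COc1cc2ccc3cc(Cl)c(OCc4ccccc4)cc3c2cc1B1OC(C)(C)C(C)(C)O1 | intermediate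
16 | 3-(benzyloxy)-6-{6-(benzyloxy)-2-[2-(4-(benzyloxy)phenyl)ethyl]-3-chlorophenyl}-2-chloro-7-methoxyphenanthrene | COc1cc2ccc3cc(Cl)c(OCc4ccccc4)cc3c2cc1-c1c(OCc2ccccc2)ccc(Cl)c1CCc1ccc(OCc2ccccc2)cc1 | intermediate
17 | 2-chloro-6-{3-chloro-6-hydroxy-2-[2-(4-hydroxyphenyl)ethyl]phenyl}-7-methoxyphenanthren-3-ol | COc1cc2ccc3cc(Cl)c(O)cc3c2cc1-c1c(O)ccc(Cl)c1CCc1ccc(O)cc1 | intermediate
18 | CNP0310669.0 (macrocyclic phenanthrene-bridged bis(bibenzyl), racemic) | COc1cc2ccc3cc(Cl)c(O)c4c3c2cc1-c1c(O)ccc(Cl)c1CCc1ccc(O)c-4c1 | target

Total step count: 11. Longest linear sequence: 7 steps (steps 1, 2, 3, 4, 9, 10, 11; the branch through steps 5, 6, 7, 8 is equally long).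

Steps most likely to fail

Step 11. Intermolecular dehydrogenative coupling through C4 (oligomerisation), C–O instead of C–C union, or further oxidation of the electron-rich biphenol once formed may take over, because the transition state of the 12-membered closure is strained. The fallback sets out from triphenol 17 and comes back at target 18. Iodination with N-iodosuccinimide (1 equiv, MeCN, −20 °C) at the most nucleophilic carbon, C4 of the phenanthrol, should give 2-chloro-6-{3-chloro-6-hydroxy-2-[2-(4-hydroxyphenyl)ethyl]phenyl}-4-iodo-7-methoxyphenanthren-3-ol F1. An intramolecular Pd-catalysed C-arylation of the ring D phenolate at its ortho carbon (Pd(OAc)2, PPh3, Cs2CO3, DMA, 110 °C, high dilution) then closes the same bond by a two-electron organometallic path (oxidative addition, attack of the phenolate carbon on the arylpalladium, reductive elimination) in place of a one-electron oxidation, and gives 18.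

Step 9. Transmetalation and reductive elimination at the tri-ortho-substituted biaryl junction may be slow, so that protodeboronation of 15 takes over. The fallback sets out from bromide 14 (with triflate 6) and comes back at 16. Bromine–lithium exchange on 14 (n-BuLi, THF, −78 °C) should give the aryllithium F2, ZnCl2 converts it into the arylzinc chloride F3, and Negishi coupling with triflate 6 (Pd(PPh3)4, THF, 60 °C) forms 16. The hindered partner is then the organometallic and no boronate is involved.

Step 5. Chlorination may occur at C4 (ortho to OH) or twice, and the regioisomers would be carried on. The fallback sets out from 7 and comes back at 9. Benzylation first (BnBr, K2CO3, DMF) gives 3-(benzyloxy)-2-bromobenzaldehyde F4. A Pd(OAc)2-catalysed ortho C–H chlorination directed by a transient imine (catalytic electron-poor aniline, N-chlorosuccinimide, ClCH2CH2Cl, 80 °C) then places Cl at the only free carbon ortho to the formyl group, which is also para to the benzyloxy group, and gives 9.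

Further compounds
F1 | step 11 | 2-chloro-6-{3-chloro-6-hydroxy-2-[2-(4-hydroxyphenyl)ethyl]phenyl}-4-iodo-7-methoxyphenanthren-3-ol | COc1cc2ccc3cc(Cl)c(O)c(I)c3c2cc1-c1c(O)ccc(Cl)c1CCc1ccc(O)cc1
F2 | step 9 | {6-(benzyloxy)-2-[2-(4-(benzyloxy)phenyl)ethyl]-3-chlorophenyl}lithium | [Li]c1c(OCc2ccccc2)ccc(Cl)c1CCc1ccc(OCc2ccccc2)cc1
F3 | step 9 | {6-(benzyloxy)-2-[2-(4-(benzyloxy)phenyl)ethyl]-3-chlorophenyl}zinc chloride | Cl[Zn]c1c(OCc2ccccc2)ccc(Cl)c1CCc1ccc(OCc2ccccc2)cc1
F4 | step 5 | 3-(benzyloxy)-2-bromobenzaldehyde | O=Cc1cccc(OCc2ccccc2)c1Br
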